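**Strategy.** The depside is cut through ring B instead of at its ester. Ring B is a resorcinol whose C1'–C2' edge (ester carbonyl carbon next to a methyl-bearing carbon) is the triple bond of a but-2-ynoate already hung on O4 of ring A, while C3'(Cl)–C4'(OH)–C5'(CH3)–C6'(OH) is a doubly silylated 4-chloro-2-methylacetoacetate. One Diels–Alder/aromatisation event forms C2'–C3' and C1'–C6' and closes ring B, so no hexasubstituted benzoic acid ever has to be coupled to a di-ortho-substituted phenol. The precursor is the ring A aryl but-2-ynoate, whose chelated 2-OH is capped as a trimethylsilyl ether in the flask so that it cannot protonate the diene.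

Key step: step 7

Remark on the chemistry: ring A is numbered C1 (CO2Me) to C6 and ring B C1' (ester carbonyl) to C6'. The target has no stereocentre, so transient sp3 centres (9, 10, 15) are left undefined as mixtures and enol ether geometries (8, 12, 13) are drawn as the expected isomers; none of them survives in 17.

Step 1
Reactants: 1 methyl 2,4-dihydroxy-3,6-dimethylbenzoate (atraric acid, commercial)
Product: 2 methyl 5-formyl-2,4-dihydroxy-3,6-dimethylbenzoate
Conditions: Cl2CHOMe, TiCl4, CH2Cl2, 0 °C to rt; then 1 M HCl (aq)
Reagents that add atoms: dichloromethyl methyl ether, COC(Cl)Cl; water, O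
Why: Rieche formylation, in which the TiCl4-activated dichloromethyl ether attacks C5, the only unsubstituted ring carbon (ortho to 4-OH, para to 2-OH), so only one regioisomer can form and aqueous work-up releases the aldehyde.

Step 2
Reactants: 2 methyl 5-formyl-2,4-dihydroxy-3,6-dimethylbenzoate
Product: 3 methyl 2,4-dihydroxy-3,5,6-trimethylbenzoate
Conditions: H2 (1 atm), 10% Pd/C, AcOH, cat. HCl, rt
Reagents that add atoms: none
Why: Catalytic hydrogenation with benzylic hydrogenolysis, the aldehyde being reduced to a benzylic alcohol whose C–O bond is activated by the ortho and para phenols and is cleaved to the methyl group, while the ester and the arene should stay untouched.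

Step 3
Reactants: 3 methyl 2,4-dihydroxy-3,5,6-trimethylbenzoate; 4 but-2-ynoic acid
Product: 5 methyl 4-(but-2-ynoyloxy)-2-hydroxy-3,5,6-trimethylbenzoate
Conditions: DCC, DMAP (cat.), CH2Cl2, 0 °C to rt
Reagents that add atoms: none
Why: Steglich esterification, expected at O4 because the 4-OH is the free and more acidic phenol whereas the 2-OH is locked in a hydrogen bond to the ester carbonyl and flanked by CO2Me and CH3; low temperature and little DMAP limit conjugate addition to the ynoate.

Step 4
Reactants: 6 ethyl propanoate; 7 2-chloro-N-methoxy-N-methylacetamide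
Product: 10 ethyl 4-chloro-2-methyl-3-oxobutanoate (racemic), via lithium ester enolate 8 (not isolated), via chelated tetrahedral adduct 9 (not isolated)
Conditions: LiN(iPr)2 (commercial solution), THF, −78 °C; then 7, −78 °C; cold 1 M HCl quench
Reagents that add atoms: none
Why: Crossed Claisen-type acylation of a preformed ester enolate by a Weinreb amide, whose N-methoxy-N-methyl adduct stays chelated to lithium until the acidic quench, so that neither over-addition nor proton transfer from the β-keto ester can occur.

Step 5
Reactants: 10 ethyl 4-chloro-2-methyl-3-oxobutanoate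
Product: 11 ethyl 4-chloro-2-methyl-3-(trimethylsilyloxy)but-2-enoate
Conditions: Me3SiCl, Et3N, pentane, rt
Reagents that add atoms: chlorotrimethylsilane, C[Si](C)(C)Cl
Why: Silyl enol ether formation on the ketone oxygen of a β-keto ester, the standard first stage of bis-silyl diene synthesis; the non-polar solvent precipitates the ammonium salt and disfavours alkylation of the amine by the chloromethyl ketone.

Step 6
Reactants: 11 ethyl 4-chloro-2-methyl-3-(trimethylsilyloxy)but-2-enoate
Product: 13 (1Z,3Z)-4-chloro-1-ethoxy-2-methyl-1,3-bis(trimethylsilyloxy)buta-1,3-diene, via lithium dienolate 12 (not isolated)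
Conditions: LiN(iPr)2 (commercial solution), THF, −78 °C; then Me3SiCl, −78 °C to rt; pentane, filtration under Ar, used crude
Reagents that add atoms: chlorotrimethylsilane, C[Si](C)(C)Cl
Why: Kinetic γ-deprotonation of the vinylogous ester at the chloromethyl group followed by O-silylation of the extended enolate, the standard second stage of 1-alkoxy-1,3-bis(silyloxy)diene synthesis, which should place chlorine on the outer side of the diene as the cycloaddition requires.

Step 7
Reactants: 5 methyl 4-(but-2-ynoyloxy)-2-hydroxy-3,5,6-trimethylbenzoate; 13 (1Z,3Z)-4-chloro-1-ethoxy-2-methyl-1,3-bis(trimethylsilyloxy)buta-1,3-diene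
Product: 17 methyl 4-[(3-chloro-4,6-dihydroxy-2,5-dimethylbenzoyl)oxy]-2-hydroxy-3,5,6-trimethylbenzoate (target), via trimethylsilyl ether 14 (not isolated), via cyclohexadiene cycloadduct 15 (not isolated), via tris(trimethylsilyl) depside 16 (not isolated)
Conditions: N,O-bis(trimethylsilyl)acetamide (1.5 equiv), CH2Cl2, rt, then evaporate; 13 (2.5 equiv), toluene, 100 °C, sealed tube, Ar; then 1 M HCl, THF, rt
Reagents that add atoms: none
Why: N,O-bis(trimethylsilyl)acetamide first caps the chelated 2-OH of ring A, so that no acidic proton destroys the ketene acetal diene. The diene then adds across the ynoate in a normal-electron-demand Diels–Alder reaction, either as one polarised cycloaddition or as conjugate addition followed by Claisen-type closure; the closest known reaction type is the cycloaddition of 1-alkoxy-1,3-bis(silyloxy)buta-1,3-dienes with acetylenic esters, which aromatises to resorcylates. Ring B closes as a six-membered carbocycle by [4+2] union of the four diene carbons with the two alkyne carbons, forming C2'–C3' and C1'–C6'. No stereocentre survives, because the two sp3 carbons of 15 (C3' and C6') become aromatic when ethanol leaves across the ring, the hydrogen coming from C3' so that chlorine stays. The only selectivity needed is regiochemical and rests on matched polarisation: the chlorine-bearing diene terminus carries the largest HOMO coefficient (donation from all three oxygens) and bonds to the electrophilic β-carbon of the aryl ynoate, while the ketene acetal carbon bonds to the α-carbon. Aqueous acid finally cleaves the three silyl ethers of 16 to give 17.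

**Compound list**

1 | methyl 2,4-dihydroxy-3,6-dimethylbenzoate | COC(=O)c1c(C)cc(O)c(C)c1O | starting material
2 | methyl 5-formyl-2,4-dihydroxy-3,6-dimethylbenzoate | COC(=O)c1c(C)c(C=O)c(O)c(C)c1O | intermediate
3 | methyl 2,4-dihydroxy-3,5,6-trimethylbenzoate | COC(=O)c1c(C)c(C)c(O)c(C)c1O | intermediate
4 | but-2-ynoic acid | CC#CC(=O)O | starting material
5 | methyl 4-(but-2-ynoyloxy)-2-hydroxy-3,5,6-trimethylbenzoate | COC(=O)c1c(C)c(C)c(OC(=O)C#CC)c(C)c1O | intermediate
6 | ethyl propanoate | CCOC(=O)CC | starting material
7 | 2-chloro-N-methoxy-N-methylacetamide | CON(C)C(=O)CCl | starting material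
8 | lithium 1-ethoxyprop-1-en-1-olate (kinetic enolate, methyl cis to ethoxy; geometry without consequence) | [Li+].C/C=C(/[O-])OCC | intermediate (not isolated)
9 | lithium 1-chloro-4-ethoxy-2-[methoxy(methyl)amino]-3-methyl-4-oxobutan-2-olate (mixture of diastereomers) | [Li+].CCOC(=O)C(C)C([O-])(CCl)N(C)OC | intermediate (not isolated)
10 | ethyl 4-chloro-2-methyl-3-oxobutanoate (racemic, enolisable centre) | CCOC(=O)C(C)C(=O)CCl | intermediate
11 | ethyl 4-chloro-2-methyl-3-(trimethylsilyloxy)but-2-enoate (E/Z mixture; this bond becomes single in 13) | CCOC(=O)C(C)=C(CCl)O[Si](C)(C)C | intermediate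
12 | lithium 4-chloro-1-ethoxy-2-methyl-3-(trimethylsilyloxy)buta-1,3-dien-1-olate (geometry as drawn for 13) | [Li+].Cl/C=C(O[Si](C)(C)C)/C(C)=C(/OCC)[O-] | intermediate (not isolated)
13 | (1Z,3Z)-4-chloro-1-ethoxy-2-methyl-1,3-bis(trimethylsilyloxy)buta-1,3-diene (chlorine trans to C2; C1=C2 geometry without consequence) | Cl/C=C(O[Si](C)(C)C)/C(C)=C(/OCC)O[Si](C)(C)C | intermediate
14 | methyl 4-(but-2-ynoyloxy)-3,5,6-trimethyl-2-(trimethylsilyloxy)benzoate | COC(=O)c1c(C)c(C)c(OC(=O)C#CC)c(C)c1O[Si](C)(C)C | intermediate (not isolated)
15 | 3-(methoxycarbonyl)-2,5,6-trimethyl-4-(trimethylsilyloxy)phenyl 3-chloro-6-ethoxy-2,5-dimethyl-4,6-bis(trimethylsilyloxy)cyclohexa-1,4-diene-1-carboxylate (diastereomer mixture at C3' and C6') | COC(=O)c1c(C)c(C)c(OC(=O)C2=C(C)C(Cl)C(O[Si](C)(C)C)=C(C)C2(OCC)O[Si](C)(C)C)c(C)c1O[Si](C)(C)C | intermediate (not isolated)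
16 | methyl 4-{[3-chloro-2,5-dimethyl-4,6-bis(trimethylsilyloxy)benzoyl]oxy}-3,5,6-trimethyl-2-(trimethylsilyloxy)benzoate | COC(=O)c1c(C)c(C)c(OC(=O)c2c(C)c(Cl)c(O[Si](C)(C)C)c(C)c2O[Si](C)(C)C)c(C)c1O[Si](C)(C)C | intermediate (not isolated)
17 | methyl 4-[(3-chloro-4,6-dihydroxy-2,5-dimethylbenzoyl)oxy]-2-hydroxy-3,5,6-trimethylbenzoate | COC(=O)c1c(C)c(C)c(OC(=O)c2c(C)c(Cl)c(O)c(C)c2O)c(C)c1O | target

**Step count and risk**

Total steps: 7. Longest linear sequence: 4 steps (steps 1, 2, 3 and 7; the diene branch, steps 4, 5, 6 and 7, is equally long).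

Most likely to fail, in this order:

Step 7. The cycloaddition may stall: the methyl group on the alkyne β-carbon and the chlorine on the diene terminus both slow the first bond formation, so thermal decay and protodesilylation of the diene could overtake it. The fallback sets out from 5 and comes back at 17; it leaves chlorine off the diene and introduces it last. Commercial ethyl 2-methylacetoacetate (CCOC(=O)C(C)C(C)=O) is silylated with Me3SiCl/Et3N to ethyl 2-methyl-3-(trimethylsilyloxy)but-2-enoate F1. LiN(iPr)2 and Me3SiCl then give 1-ethoxy-2-methyl-1,3-bis(trimethylsilyloxy)buta-1,3-diene F2, which is less hindered and more nucleophilic than 13. Heating F2 with 14 (made from 5 as in step 7) should give the chlorine-free cyclohexadiene cycloadduct F3, which loses ethanol to the tris(trimethylsilyl) chlorine-free depside F4. Acidic work-up gives methyl 4-[(2,4-dihydroxy-3,6-dimethylbenzoyl)oxy]-2-hydroxy-3,5,6-trimethylbenzoate F5. Electrophilic chlorination with SO2Cl2 (1 equiv, Et2O, 0 °C) should then place chlorine on C3', the only aromatic C–H of the molecule (ortho to 4'-OH, para to 6'-OH), to reach 17.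

Step 6. Deprotonation next to chlorine may go astray: the lithium dienolate can lose chloride, condense with itself or be silylated on carbon, and the diene may hydrolyse during isolation. The fallback sets out from 10 and comes back at 13; it uses soft enolisation and no lithium species. Compound 10 is treated with Me3SiOTf (2.2 equiv) and Et3N in Et2O at 0 °C, which silylates both enolisable positions in one flask, and 13 is obtained after separation of the ammonium triflate layer. This fallback makes no compound outside the list (F0).

Step 4. The ester enolate may displace chloride or deprotonate the chloroacetamide instead of adding to its carbonyl group. The fallback sets out from 6 and comes back at 10; it replaces the basic enolate by a neutral nucleophile. Compound 6 is converted (LiN(iPr)2, Me3SiCl, THF, −78 °C) into the silyl ketene acetal 1-ethoxy-1-(trimethylsilyloxy)prop-1-ene F6. F6 is C-acylated by chloroacetyl chloride (ClCC(=O)Cl; CH2Cl2, 0 °C to rt) with loss of Me3SiCl to give 10.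

Further compounds
F1 | step 7 | ethyl 2-methyl-3-(trimethylsilyloxy)but-2-enoate | CCOC(=O)C(C)=C(C)O[Si](C)(C)C
F2 | step 7 | 1-ethoxy-2-methyl-1,3-bis(trimethylsilyloxy)buta-1,3-diene | C=C(O[Si](C)(C)C)/C(C)=C(/OCC)O[Si](C)(C)C
F3 | step 7 | 3-(methoxycarbonyl)-2,5,6-trimethyl-4-(trimethylsilyloxy)phenyl 6-ethoxy-2,5-dimethyl-4,6-bis(trimethylsilyloxy)cyclohexa-1,4-diene-1-carboxylate (racemic) | COC(=O)c1c(C)c(C)c(OC(=O)C2=C(C)CC(O[Si](C)(C)C)=C(C)C2(OCC)O[Si](C)(C)C)c(C)c1O[Si](C)(C)C
F4 | step 7 | methyl 4-{[3,6-dimethyl-2,4-bis(trimethylsilyloxy)benzoyl]oxy}-3,5,6-trimethyl-2-(trimethylsilyloxy)benzoate | COC(=O)c1c(C)c(C)c(OC(=O)c2c(C)cc(O[Si](C)(C)C)c(C)c2O[Si](C)(C)C)c(C)c1O[Si](C)(C)C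
F5 | step 7 | methyl 4-[(2,4-dihydroxy-3,6-dimethylbenzoyl)oxy]-2-hydroxy-3,5,6-trimethylbenzoate | COC(=O)c1c(C)c(C)c(OC(=O)c2c(C)cc(O)c(C)c2O)c(C)c1O
F0 | step 6 | none | none
F6 | step 4 | 1-ethoxy-1-(trimethylsilyloxy)prop-1-ene | CC=C(OCC)O[Si](C)(C)C
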